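**Plan**
1. Retrosynthesis: the two acetates come last; the C2–O bond and the C3 carbinol go back to a 3-ketone; the C9–C10 bond of ring B is cut together with re-closure of a C2–C10 cyclopropane bond (a bicyclo[3.1.0]hexan-2-one); then the cyclopropane CH2 (C1), the C2=C10 bond (ring-closing metathesis) and the C4–C5 bond (Claisen) are cut, which leaves methyl farnesoate (C5–C15 with C16, C17, C20).
2. Forward: the terminal (E)-methyl group of the farnesoate chain is oxidised and methylated; a Reformatsky–Claisen rearrangement adds C3 and C4 with the gem-dimethyl group; vinyl ketone formation and metathesis give a cyclopentenone (C2, C3, C4, C5, C10); cyclopropanation adds C1; the key step enlarges the five-membered ring to ring A and closes ring B in one event; C2 and C3 are then oxygenated.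
3. Enabling feature: in the acylcyclopropane the C3 carbonyl activates the C2–C10 bond, C10 is a methyl-bearing tertiary cyclopropane carbon, and C5 carries a two-carbon tether (C6, C7) to the (E)-C8=C9 alkene, so C9 can reach the rear of C10 through a six-membered chair; strain release drives the bond formation, and the ester-conjugated C13=C14 alkene stays out.
4. Stereochemistry: the carbinol from a catalytic asymmetric methyl addition sets C5 by chirality transfer; C5 sends the cyclopropane to the opposite face; inversion at C10 gives the trans ring fusion; (E)-alkene geometry in a chair sets C9; the C2 acetate enters anti to axial C20; C3 is set by equatorial hydride delivery.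

Key step: step 8

Remarks: methyl (2E,6E)-farnesoate is taken as a purchasable material (it is one oxidation–esterification from farnesol); ring and side-chain atoms are numbered as in labdane throughout (C1–C10 ring carbons, C11–C16 side chain, C17 on C8, C18 and C19 on C4, C20 on C10).

**Route**

Step 1
Reactants: 1 methyl (2E,6E)-3,7,11-trimethyldodeca-2,6,10-trienoate (methyl farnesoate)
Product: 3 methyl (2E,6E,10E)-3,7,11-trimethyl-12-oxododeca-2,6,10-trienoate, via allylic alcohol 2 (not isolated)
Conditions: SeO2 (cat.), tBuOOH, salicylic acid (cat.), CH2Cl2, 0 °C to rt; crude in CH2Cl2, MnO2, rt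
Reagents that add atoms: tert-butyl hydroperoxide CC(C)(C)OO
Why: Allylic oxidation with SeO2/tBuOOH (ene reaction, then [2,3]-sigmatropic shift) is selective for the (E)-methyl group of the terminal trisubstituted alkene over the internal and the ester-conjugated alkenes, and MnO2 oxidises only the allylic alcohol, so alcohol and enal converge on 3 with the (10E) geometry kept.

Step 2
Reactants: 3 methyl (2E,6E,10E)-3,7,11-trimethyl-12-oxododeca-2,6,10-trienoate
Product: 4 methyl (2E,6E,10E,12R)-12-hydroxy-3,7,11-trimethyltrideca-2,6,10-trienoate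
Conditions: Me2Zn, (+)-3-exo-morpholinoisoborneol (cat.), toluene/hexane, 0 °C to rt; aq. NH4Cl
Reagents that add atoms: dimethylzinc C[Zn]C
Why: Amino-alcohol-catalysed enantioselective dialkylzinc addition to an α-branched enal; the (+)-ligand is chosen because the (−)-series gives (S)-carbinols, so the (R)-carbinol is expected, and Me2Zn leaves the ester alone.

Step 3
Reactants: 4 methyl (2E,6E,10E,12R)-12-hydroxy-3,7,11-trimethyltrideca-2,6,10-trienoate
Product: 5 methyl (2E,6E,10E,12R)-12-(2-bromo-2-methylpropanoyloxy)-3,7,11-trimethyltrideca-2,6,10-trienoate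
Conditions: 2-bromo-2-methylpropanoyl bromide, pyridine, CH2Cl2, 0 °C
Reagents that add atoms: 2-bromo-2-methylpropanoyl bromide CC(C)(Br)C(=O)Br
Why: Plain O-acylation of the secondary allylic alcohol under pyridine buffering, with no effect on the carbinol configuration.

Step 4
Reactants: 5 methyl (2E,6E,10E,12R)-12-(2-bromo-2-methylpropanoyloxy)-3,7,11-trimethyltrideca-2,6,10-trienoate
Product: 8 (3S,4E)-3-[(3E,7E)-9-methoxy-3,7-dimethyl-9-oxonona-3,7-dienyl]-2,2,4-trimethylhex-4-enoic acid, via silyl ketene acetal 6 (not isolated), via trimethylsilyl ester 7 (not isolated)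
Conditions: Zn dust (activated), Me3SiCl, THF, reflux; aq. HCl work-up
Reagents that add atoms: chlorotrimethylsilane C[Si](C)(C)Cl (silicon in 6 and 7 only)
Why: Reformatsky–Claisen rearrangement: zinc inserts into the C–Br bond without any strong base (the γ-acidic enoate is not touched) and the silyl ketene acetal rearranges through a chair with the carbinol methyl group and the long chain both equatorial, so the (R)-carbinol and the (E)-alkene are transferred into (S)-configured C5 and an (E)-trisubstituted alkene, while C4 arrives with its two methyl groups.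

Step 5
Reactants: 8 (3S,4E)-3-[(3E,7E)-9-methoxy-3,7-dimethyl-9-oxonona-3,7-dienyl]-2,2,4-trimethylhex-4-enoic acid
Product: 10 methyl (2E,6E,10S)-10-[(2E)-but-2-en-2-yl]-3,7,11,11-tetramethyl-12-oxotetradeca-2,6,13-trienoate, via acid chloride 9 (not isolated)
Conditions: 1-chloro-N,N,2-trimethylprop-1-en-1-amine, CH2Cl2, 0 °C to rt; then CH2=CHSnBu3, PdCl2(PPh3)2 (cat.), toluene, 70 °C
Reagents that add atoms: 1-chloro-N,N,2-trimethylprop-1-en-1-amine CC(C)=C(Cl)N(C)C (chlorine in 9 only); tributyl(vinyl)stannane C=C[Sn](CCCC)(CCCC)CCCC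
Why: Neutral acid chloride formation avoids acid-induced lactonisation of the γ,δ-unsaturated acid, and Stille acylation with the vinylstannane gives the vinyl ketone without touching the methyl ester, which a vinyl Grignard reagent would attack.

Step 6
Reactants: 10 methyl (2E,6E,10S)-10-[(2E)-but-2-en-2-yl]-3,7,11,11-tetramethyl-12-oxotetradeca-2,6,13-trienoate
Product: 11 methyl (2E,6E)-3,7-dimethyl-9-[(1S)-2,5,5-trimethyl-4-oxocyclopent-2-en-1-yl]nona-2,6-dienoate
Conditions: second-generation Hoveyda–Grubbs catalyst (5–10 mol%), toluene (high dilution), 80 °C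
Reagents that add atoms: none
Why: Ring-closing metathesis between the vinyl ketone and the trisubstituted butenyl group forms the five-membered enone (helped by the gem-dimethyl group) with loss of propene, and C5 is not epimerised under these neutral conditions.

Step 7
Reactants: 11 methyl (2E,6E)-3,7-dimethyl-9-[(1S)-2,5,5-trimethyl-4-oxocyclopent-2-en-1-yl]nona-2,6-dienoate
Product: 12 methyl (2E,6E)-3,7-dimethyl-9-[(1S,2S,5S)-1,3,3-trimethyl-4-oxobicyclo[3.1.0]hexan-2-yl]nona-2,6-dienoate (side chain trans to the cyclopropane CH2)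
Conditions: Me3S(O)I, NaH, DMSO, rt; then 11, rt to 50 °C
Reagents that add atoms: trimethylsulfoxonium iodide C[S+](C)(C)=O.[I-]
Why: Corey–Chaykovsky cyclopropanation: the sulfoxonium ylide adds to C10 of the cyclopentenone anti to the neighbouring C5 side chain and the enolate closes the three-membered ring, so the new CH2 (C1) stands trans to the side chain, while the less electrophilic β,β-disubstituted enoate is expected to stay intact.

Step 8
Reactants: 12 methyl (2E,6E)-3,7-dimethyl-9-[(1S,2S,5S)-1,3,3-trimethyl-4-oxobicyclo[3.1.0]hexan-2-yl]nona-2,6-dienoate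
Product: 14 methyl (5S,9R,10S,13E)-3-oxolabda-7,13-dien-15-oate (ent-labdane series, trans-decalin), via aluminium enolate 13 (not isolated)
Conditions: MeAlCl2 (2.5 equiv), CH2Cl2, −78 °C to −30 °C; sat. aq. NaHCO3
Reagents that add atoms: methylaluminium dichloride C[Al](Cl)Cl (aluminium and chlorine in 13 only)
Why: MeAlCl2 binds the ketone oxygen and the C2–C10 cyclopropane bond breaks toward the methyl-bearing tertiary carbon C10 as the C8=C9 alkene attacks C10 from the rear, giving an aluminium enolate and the tertiary C8 cation, which loses H7 to the Al–Me group (methane) to leave the C7=C8 alkene. The closest known reaction is the Lewis-acid-induced opening of acylcyclopropanes with olefin participation, a cation–olefin cyclization shown on 5-methylbicyclo[3.1.0]hexan-2-ones. Ring B closes 6-endo-trig at the alkene (6-exo-tet at C10), and ring A arises at the same time by enlargement of the cyclopentanone as the internal cyclopropane bond breaks. C10 is set by inversion at the cyclopropane carbon, so the side chain trans to the cyclopropane CH2 leads to the trans-decalin; C9 is set by the (E)-alkene in a chair transition state that places C11 equatorial and H9 anti to C20; C5 is carried in unchanged. The step needs cleavage of the internal and not the external cyclopropane bond (secured by the methyl group on C10 and by a tether that can only reach C10), a stop after one ring (the C13=C14 alkene is deactivated by the complexed ester), and proton loss toward C7 (the axial H7 is the kinetically favoured one, and the alkylaluminium removes the proton irreversibly so the alkene is not equilibrated).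

Step 9
Reactants: 14 methyl (5S,9R,10S,13E)-3-oxolabda-7,13-dien-15-oate
Product: 16 methyl (2S,5S,9R,10S,13E)-2-acetoxy-3-oxolabda-7,13-dien-15-oate, via silyl enol ether 15 (not isolated)
Conditions: Me3SiOTf, Et3N, CH2Cl2, 0 °C; pentane/aq. NaHCO3 work-up; crude 15, Pb(OAc)4, CH2Cl2, 0 °C
Reagents that add atoms: trimethylsilyl trifluoromethanesulfonate C[Si](C)(C)OS(=O)(=O)C(F)(F)F (silicon in 15 only); lead tetraacetate CC(=O)O[Pb](OC(C)=O)(OC(C)=O)OC(C)=O
Why: Soft enolisation can only go toward C2 because C4 is quaternary, and lead tetraacetate acetoxylation of the silyl enol ether (a Rubottom-type α-oxygenation that leaves isolated alkenes alone) brings the acetate to C2 from the face opposite to the axial methyl groups on C10 and C4, giving the equatorial (2S) acetate, which is also the more stable epimer.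

Step 10
Reactants: 16 methyl (2S,5S,9R,10S,13E)-2-acetoxy-3-oxolabda-7,13-dien-15-oate
Product: 18 (2S,3R,5S,9R,10S,13E)-2,3-dihydroxylabda-7,13-dien-15-oic acid, via hydroxy acetate 17 (not isolated)
Conditions: LiBH(s-Bu)3, THF, −78 °C; then MeOH, aq. LiOH, rt; aq. citric acid
Reagents that add atoms: lithium hydroxide [Li+].[OH-]
Why: The bulky borohydride approaches the 4,4-dimethyl-3-ketone along the equatorial trajectory (steric approach control, as with 3-oxo triterpenoids) and gives the axial (3R) alcohol cis to the C2 oxygen while the β,β-disubstituted enoate resists hydride; hydroxide then cleaves the methyl ester and the acetate, so any acetyl migration is of no consequence.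

Step 11
Reactants: 18 (2S,3R,5S,9R,10S,13E)-2,3-dihydroxylabda-7,13-dien-15-oic acid
Product: 20 (2S,3R,5S,9R,10S,13E)-2,3-diacetoxylabda-7,13-dien-15-oic acid (ent-2α,3α-diacetoxylabda-7,13E-dien-15-oic acid), via mixed anhydride 19 (not isolated)
Conditions: Ac2O, pyridine, DMAP (cat.), 40 °C; then H2O/THF, rt
Reagents that add atoms: acetic anhydride CC(=O)OC(C)=O
Why: DMAP-catalysed acetylation esterifies both the equatorial C2 and the hindered axial C3 hydroxyl groups, and the mixed anhydride formed at the carboxyl group is hydrolysed on aqueous work-up to release the acid.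

**Compound list**

1 | methyl (2E,6E)-3,7,11-trimethyldodeca-2,6,10-trienoate | COC(=O)/C=C(C)/CC/C=C(C)/CCC=C(C)C | starting material
2 | methyl (2E,6E,10E)-12-hydroxy-3,7,11-trimethyldodeca-2,6,10-trienoate | COC(=O)/C=C(C)/CC/C=C(C)/CC/C=C(C)/CO | intermediate
3 | methyl (2E,6E,10E)-3,7,11-trimethyl-12-oxododeca-2,6,10-trienoate | COC(=O)/C=C(C)/CC/C=C(C)/CC/C=C(C)/C=O | intermediate
4 | methyl (2E,6E,10E,12R)-12-hydroxy-3,7,11-trimethyltrideca-2,6,10-trienoate | C[C@@H](O)/C(C)=C/CC/C(C)=C/CC/C(C)=C/C(=O)OC | intermediate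
5 | methyl (2E,6E,10E,12R)-12-(2-bromo-2-methylpropanoyloxy)-3,7,11-trimethyltrideca-2,6,10-trienoate | C[C@@H](OC(=O)C(C)(C)Br)/C(C)=C/CC/C(C)=C/CC/C(C)=C/C(=O)OC | intermediate
6 | trimethylsilyl ketene acetal of 5 (Me2C=C(OSiMe3)–O– on the (R)-carbinol) | C[C@@H](OC(O[Si](C)(C)C)=C(C)C)/C(C)=C/CC/C(C)=C/CC/C(C)=C/C(=O)OC | intermediate
7 | trimethylsilyl ester of acid 8 | C[Si](C)(C)OC(=O)C(C)(C)[C@@H](CC/C(C)=C/CC/C(C)=C/C(=O)OC)/C(C)=C/C | intermediate
8 | (3S,4E)-3-[(3E,7E)-9-methoxy-3,7-dimethyl-9-oxonona-3,7-dienyl]-2,2,4-trimethylhex-4-enoic acid | OC(=O)C(C)(C)[C@@H](CC/C(C)=C/CC/C(C)=C/C(=O)OC)/C(C)=C/C | intermediate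
9 | acid chloride of 8 | ClC(=O)C(C)(C)[C@@H](CC/C(C)=C/CC/C(C)=C/C(=O)OC)/C(C)=C/C | intermediate
10 | methyl (2E,6E,10S)-10-[(2E)-but-2-en-2-yl]-3,7,11,11-tetramethyl-12-oxotetradeca-2,6,13-trienoate | C=CC(=O)C(C)(C)[C@@H](CC/C(C)=C/CC/C(C)=C/C(=O)OC)/C(C)=C/C | intermediate
11 | methyl (2E,6E)-3,7-dimethyl-9-[(1S)-2,5,5-trimethyl-4-oxocyclopent-2-en-1-yl]nona-2,6-dienoate | O=C1C=C(C)[C@H](CC/C(C)=C/CC/C(C)=C/C(=O)OC)C1(C)C | intermediate
12 | methyl (2E,6E)-3,7-dimethyl-9-[(1S,2S,5S)-1,3,3-trimethyl-4-oxobicyclo[3.1.0]hexan-2-yl]nona-2,6-dienoate | O=C1[C@H]2C[C@@]2(C)[C@H](CC/C(C)=C/CC/C(C)=C/C(=O)OC)C1(C)C | intermediate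
13 | dichloroaluminium enolate (C2=C3–O–AlCl2) of 14 | Cl[Al](Cl)OC1=CC[C@@]2(C)[C@H](CC/C(C)=C/C(=O)OC)C(C)=CC[C@@H]2C1(C)C | intermediate
14 | methyl (5S,9R,10S,13E)-3-oxolabda-7,13-dien-15-oate | O=C1CC[C@@]2(C)[C@H](CC/C(C)=C/C(=O)OC)C(C)=CC[C@@H]2C1(C)C | intermediate
15 | trimethylsilyl enol ether (C2=C3–OSiMe3) of 14 | C[Si](C)(C)OC1=CC[C@@]2(C)[C@H](CC/C(C)=C/C(=O)OC)C(C)=CC[C@@H]2C1(C)C | intermediate
16 | methyl (2S,5S,9R,10S,13E)-2-acetoxy-3-oxolabda-7,13-dien-15-oate | CC(=O)O[C@H]1C[C@@]2(C)[C@H](CC/C(C)=C/C(=O)OC)C(C)=CC[C@@H]2C(C)(C)C1=O | intermediate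
17 | methyl (2S,3R,5S,9R,10S,13E)-2-acetoxy-3-hydroxylabda-7,13-dien-15-oate | CC(=O)O[C@H]1C[C@@]2(C)[C@H](CC/C(C)=C/C(=O)OC)C(C)=CC[C@@H]2C(C)(C)[C@H]1O | intermediate
18 | (2S,3R,5S,9R,10S,13E)-2,3-dihydroxylabda-7,13-dien-15-oic acid | O[C@H]1C[C@@]2(C)[C@H](CC/C(C)=C/C(=O)O)C(C)=CC[C@@H]2C(C)(C)[C@H]1O | intermediate
19 | mixed acetic anhydride of 20 at C15 | CC(=O)O[C@H]1C[C@@]2(C)[C@H](CC/C(C)=C/C(=O)OC(C)=O)C(C)=CC[C@@H]2C(C)(C)[C@H]1OC(C)=O | intermediate
20 | (2S,3R,5S,9R,10S,13E)-2,3-diacetoxylabda-7,13-dien-15-oic acid | CC(=O)O[C@H]1C[C@@]2(C)[C@H](CC/C(C)=C/C(=O)O)C(C)=CC[C@@H]2C(C)(C)[C@H]1OC(C)=O | target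

**Step count and risks**

Total step count: 11. Longest linear sequence: 11 steps (1 to 20).

Step 8. After ring B has closed, proton loss from the C8 cation may not be selective for H7, so exocyclic or tetrasubstituted alkene isomers may form, or the cation may be captured by chloride or rearrange by hydride shift. The fallback sets out from 12 and comes back at 14. The cyclization is ended on purpose by chloride capture with SnCl4 in CH2Cl2 at −78 °C, which should give the tertiary chloride methyl (13E)-8-chloro-3-oxo-ent-labd-13-en-15-oate F1 with the C–Cl bond equatorial and anti to C20. An equatorial C–Cl bond has only the C17 hydrogens antiperiplanar, so E2 elimination with DBU in hot toluene should give the exocyclic alkene methyl (13E)-3-oxo-ent-labda-8(17),13-dien-15-oate F2. A one-position isomerisation by hydrogen atom transfer (Co(salen)Cl cat., PhSiH3 cat., benzene, rt) should then move the double bond into the ring toward the less hindered C7 and give 14.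

Step 7. Conjugate addition of the ylide to the hindered β,β-disubstituted enone may be slow, so γ-deprotonation at C5 (loss of enantiomeric purity) or attack at the enoate may compete. The fallback sets out from 11 and comes back at 12, and builds the cyclopropane stepwise without a basic ylide. CuI-catalysed conjugate addition of (isopropoxydimethylsilyl)methylmagnesium chloride in THF at −78 °C to 0 °C, anti to the side chain, should give the silylmethyl ketone F3. Tamao oxidation (H2O2, KF, KHCO3, THF/MeOH) should give the hydroxymethyl ketone F4, and MsCl/Et3N the mesylate F5. DBU then closes the three-membered ring by intramolecular enolate alkylation, since only C2 can enolise, and gives 12.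

Step 6. Catalyst turnover may be slow because one partner is an electron-poor vinyl ketone and the other a trisubstituted alkene, which would allow oligomerisation of the vinyl ketone or ring closure onto the C8=C9 alkene. The fallback sets out from 10 and comes back at 11. Luche reduction (NaBH4, CeCl3·7H2O, MeOH, −78 °C) should give the allylic alcohol F6 as a mixture of carbinol epimers, which is of no consequence. Ring-closing metathesis started at the electron-rich allylic alcohol olefin (second-generation Grubbs catalyst, CH2Cl2, 40 °C) should give the cyclopentenol F7, and MnO2 oxidation in CH2Cl2 returns the enone 11.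

**Further compounds**

F1 | step 8 | methyl (13E)-8-chloro-3-oxo-ent-labd-13-en-15-oate (Cl equatorial, anti to C20) | O=C1CC[C@@]2(C)[C@H](CC/C(C)=C/C(=O)OC)[C@@](C)(Cl)CC[C@@H]2C1(C)C
F2 | step 8 | methyl (13E)-3-oxo-ent-labda-8(17),13-dien-15-oate | O=C1CC[C@@]2(C)[C@H](CC/C(C)=C/C(=O)OC)C(=C)CC[C@@H]2C1(C)C
F3 | step 7 | methyl (2E,6E)-9-[2-(isopropoxydimethylsilylmethyl)-2,5,5-trimethyl-4-oxocyclopentyl]-3,7-dimethylnona-2,6-dienoate (silylmethyl group trans to the side chain, C5 as in 11) | O=C1C[C@@](C)(C[Si](C)(C)OC(C)C)[C@H](CC/C(C)=C/CC/C(C)=C/C(=O)OC)C1(C)C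
F4 | step 7 | methyl (2E,6E)-9-[2-(hydroxymethyl)-2,5,5-trimethyl-4-oxocyclopentyl]-3,7-dimethylnona-2,6-dienoate (hydroxymethyl group trans to the side chain) | O=C1C[C@@](C)(CO)[C@H](CC/C(C)=C/CC/C(C)=C/C(=O)OC)C1(C)C
F5 | step 7 | methanesulfonate of F4 | O=C1C[C@@](C)(COS(C)(=O)=O)[C@H](CC/C(C)=C/CC/C(C)=C/C(=O)OC)C1(C)C
F6 | step 6 | methyl (2E,6E,10S)-10-[(2E)-but-2-en-2-yl]-12-hydroxy-3,7,11,11-tetramethyltetradeca-2,6,13-trienoate (carbinol epimers) | C=CC(O)C(C)(C)[C@@H](CC/C(C)=C/CC/C(C)=C/C(=O)OC)/C(C)=C/C
F7 | step 6 | methyl (2E,6E)-9-[(1S)-4-hydroxy-2,5,5-trimethylcyclopent-2-en-1-yl]-3,7-dimethylnona-2,6-dienoate (carbinol epimers) | OC1C=C(C)[C@H](CC/C(C)=C/CC/C(C)=C/C(=O)OC)C1(C)C
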